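**Retrosynthetic overview**
1. The target is 2-amino-3-(2-methylpyridin-4-yl)phenol N-acylated by 13-(acetylthio)tridecanoic acid. The last step forms C8–C9 of the tridecanoyl chain by a Ni-electrocatalytic doubly decarboxylative C(sp3)–C(sp3) coupling of two N-hydroxyphthalimide esters, a reductive Kolbe-type union that gives the unprotected target directly.
2. Enabling feature: the unbranched, heteroatom-free (CH2)12 run C2–C13. C8 lies seven bonds from amide C1 and C9 five bonds from S, and both are plain CH2 groups. Each therefore maps onto the carboxyl-bearing carbon of a cheap acid (azelaic acid half-ester, 6-bromohexanoic acid), the primary radicals have nothing to eliminate or epimerise, and the benzene and pyridine rings are remote spectators.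
3. Large half: anilide C–N bond (carbodiimide coupling), then the biaryl bond between benzene C3 and pyridine C4 (Suzuki–Miyaura).
4. Small half: C–S bond by SN2 with thioacetate on 6-bromohexanoic acid.
5. Ring order: no ring is formed. The benzene and pyridine rings are bought intact and joined in step 1.

Key step: step 7

Remark on the chemistry: the target has no stereocentre and its biaryl axis rotates freely. It is therefore achiral, no enantiomer question arises, and the SMILES carry no stereodescriptors.

**Step 1**
Reactants: 1 2-amino-3-bromophenol; 2 2-methyl-4-(4,4,5,5-tetramethyl-1,3,2-dioxaborolan-2-yl)pyridine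
Product: 3 2-amino-3-(2-methylpyridin-4-yl)phenol
Conditions: Pd(dppf)Cl2·CH2Cl2 (5 mol %), K2CO3, degassed 1,4-dioxane/H2O, 90 °C, Ar
Reagents that add atoms: none
Why: Suzuki–Miyaura coupling of an aryl bromide with a 4-pyridyl boronate, a boronate class that resists protodeboronation, is well precedented on unprotected ortho-bromoanilines and phenols when a chelating ferrocenylphosphine palladium catalyst and degassed aqueous carbonate are used.

**Step 2**
Reactants: 3 2-amino-3-(2-methylpyridin-4-yl)phenol; 4 9-methoxy-9-oxononanoic acid (monomethyl azelate)
Product: 5 methyl 9-{[2-hydroxy-6-(2-methylpyridin-4-yl)phenyl]amino}-9-oxononanoate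
Conditions: DIC, HOAt, CH2Cl2/DMF, rt to 40 °C
Reagents that add atoms: none
Why: Carbodiimide/HOAt amide coupling should end at nitrogen, because any ester formed at the neighbouring phenol oxygen passes its acyl group on by a fast O→N acyl shift through a five-membered intermediate, while the methyl ester end of 4 is inert.

**Step 3**
Reactants: 5 methyl 9-{[2-hydroxy-6-(2-methylpyridin-4-yl)phenyl]amino}-9-oxononanoate
Product: 6 9-{[2-hydroxy-6-(2-methylpyridin-4-yl)phenyl]amino}-9-oxononanoic acid
Conditions: LiOH·H2O, THF/MeOH/H2O, rt; then 1 M HCl to pH ≈ 5
Reagents that add atoms: lithium hydroxide, [Li+].[OH-]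
Why: Saponification (BAc2) of the unhindered methyl ester is much faster than attack on the hindered secondary anilide, it also cleaves any aryl ester carried over from step 2, and adjustment to the isoelectric pH allows isolation of the amphoteric acid.

**Step 4**
Reactants: 6 9-{[2-hydroxy-6-(2-methylpyridin-4-yl)phenyl]amino}-9-oxononanoic acid
Product: 7 1,3-dioxoisoindolin-2-yl 9-{[2-hydroxy-6-(2-methylpyridin-4-yl)phenyl]amino}-9-oxononanoate
Conditions: N-hydroxyphthalimide, DIC, CH2Cl2/DMF, 0 °C to rt, no DMAP; filtration, short silica plug
Reagents that add atoms: N-hydroxyphthalimide, O=C1c2ccccc2C(=O)N1O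
Why: In this Steglich-type carbodiimide esterification run without DMAP, the acidic, α-effect-nucleophilic N–OH of N-hydroxyphthalimide should intercept the O-acylisourea much faster than the hindered, intramolecularly hydrogen-bonded phenol O–H.

**Step 5**
Reactants: 8 6-bromohexanoic acid
Product: 9 6-(acetylthio)hexanoic acid
Conditions: KSAc, DMF, rt; dilute acid work-up
Reagents that add atoms: potassium thioacetate, CC(=O)[S-].[K+]
Why: SN2 displacement of a primary bromide by the soft thioacetate anion, which is too weak a base to be quenched by the free carboxylic acid.

**Step 6**
Reactants: 9 6-(acetylthio)hexanoic acid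
Product: 10 1,3-dioxoisoindolin-2-yl 6-(acetylthio)hexanoate
Conditions: N-hydroxyphthalimide, DIC, DMAP (5 mol %), CH2Cl2, rt
Reagents that add atoms: N-hydroxyphthalimide, O=C1c2ccccc2C(=O)N1O
Why: Steglich-type esterification gives the bench-stable redox-active ester, and the S-alkyl thioacetate is inert to carbodiimide and N-hydroxyphthalimide at room temperature.

**Step 7**
Reactants: 7 1,3-dioxoisoindolin-2-yl 9-{[2-hydroxy-6-(2-methylpyridin-4-yl)phenyl]amino}-9-oxononanoate; 10 1,3-dioxoisoindolin-2-yl 6-(acetylthio)hexanoate (3 equiv)
Product: 11 echinoclathrine B, S-(13-{[2-hydroxy-6-(2-methylpyridin-4-yl)phenyl]amino}-13-oxotridecyl) ethanethioate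
Conditions: NiCl2·6H2O (20 mol %), 2,6-bis(pyrazol-1-yl)pyridine (20 mol %), NaI, DMF, undivided cell, (+) Zn | (−) Ni foam, constant current until both esters are consumed, rt, Ar; aq. NH4Cl/EDTA work-up
Reagents that add atoms: none
Why: Low-valent nickel, regenerated at the cathode while the zinc anode dissolves, transfers one electron to each N-acyloxyphthalimide, which fragments into phthalimide anion, CO2 and a primary alkyl radical; the 7-(arylcarbamoyl)heptyl radical from 7 and the 5-(acetylthio)pentyl radical from 10 are captured in turn by nickel, and reductive elimination from the dialkylnickel(III) species forms the C8–C9 bond and with it the complete, unprotected target. The closest known reaction type is this one itself, the Ni-electrocatalytic doubly decarboxylative C(sp3)–C(sp3) cross-coupling of two redox-active esters, the reductive counterpart of the mixed Kolbe electrolysis, which is established for primary/primary pairs. No ring is closed and no stereocentre is created, so neither a mode of closure nor a stereocontrol element is needed. The selectivity required is cross- over homocoupling, which is only statistical for two primary radicals and is therefore pushed by the threefold excess of the cheap ester 10, while the basic pyridine ring present in only one partner should make the neutral bis(thioacetate) dimer, the mono-pyridine product 11 and the bis-pyridine dimer easy to separate. Chemoselectivity rests on the reductive regime: the active esters are reduced well before an S-alkyl thioacetate, an anilide or a pyridine, S-alkyl thioesters are not expected to add oxidatively to nickel at room temperature, the oxidation-prone 2-acylaminophenol ring (which a true anodic Kolbe electrolysis would destroy) is shielded because zinc is oxidised first, and phthalimide anion is too weak a base to turn the phenol into an acyl acceptor. Because both radical centres sit in a plain methylene chain, no β-scission is open to them, and a 1,5-hydrogen shift or attack on sulfur within the 5-(acetylthio)pentyl radical should be slower than capture by nickel.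

**Compound list**
1 | 2-amino-3-bromophenol | Nc1c(O)cccc1Br | starting material
2 | 2-methyl-4-(4,4,5,5-tetramethyl-1,3,2-dioxaborolan-2-yl)pyridine | Cc1cc(ccn1)B1OC(C)(C)C(C)(C)O1 | starting material
3 | 2-amino-3-(2-methylpyridin-4-yl)phenol | Nc1c(O)cccc1-c1ccnc(C)c1 | intermediate
4 | 9-methoxy-9-oxononanoic acid (monomethyl azelate) | COC(=O)CCCCCCCC(=O)O | starting material
5 | methyl 9-{[2-hydroxy-6-(2-methylpyridin-4-yl)phenyl]amino}-9-oxononanoate | COC(=O)CCCCCCCC(=O)Nc1c(O)cccc1-c1ccnc(C)c1 | intermediate
6 | 9-{[2-hydroxy-6-(2-methylpyridin-4-yl)phenyl]amino}-9-oxononanoic acid | OC(=O)CCCCCCCC(=O)Nc1c(O)cccc1-c1ccnc(C)c1 | intermediate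
7 | 1,3-dioxoisoindolin-2-yl 9-{[2-hydroxy-6-(2-methylpyridin-4-yl)phenyl]amino}-9-oxononanoate | O=C(CCCCCCCC(=O)Nc1c(O)cccc1-c1ccnc(C)c1)ON1C(=O)c2ccccc2C1=O | intermediate
8 | 6-bromohexanoic acid | OC(=O)CCCCCBr | starting material
9 | 6-(acetylthio)hexanoic acid | CC(=O)SCCCCCC(=O)O | intermediate
10 | 1,3-dioxoisoindolin-2-yl 6-(acetylthio)hexanoate | CC(=O)SCCCCCC(=O)ON1C(=O)c2ccccc2C1=O | intermediate
11 | echinoclathrine B | CC(=O)SCCCCCCCCCCCCC(=O)Nc1c(O)cccc1-c1ccnc(C)c1 | target

**Total step count:** 7. **Longest linear sequence:** 5 (steps 1, 2, 3, 4, 7).

**Steps most likely to fail**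

Step 7. Three processes could erode the cross-coupling: statistical homocoupling of each ester, premature hydrogen uptake by the alkyl radicals or alkylnickel species (decarboxylative reduction), and slowing of the nickel cycle by coordination of sulfur or pyridine nitrogen. Fallback: the same C8–C9 bond is made at the very start by a classical anodic mixed Kolbe electrolysis, on fragments that carry neither sulfur, phenol nor pyridine. The fallback sets out from 4 and 8. Co-electrolysis of 4 with an excess of 8 (Pt anode and cathode, MeOH, acids partly neutralised with NaOMe, high current density, 40–50 °C) should give methyl 13-bromotridecanoate F1. LiOH in THF/H2O at 0 °C then gives 13-bromotridecanoic acid F2, and potassium thioacetate in DMF gives 13-(acetylthio)tridecanoic acid F3. DIC/HOAt coupling of F3 with 3 comes back to the route at 11.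

Step 4. Acylation of the phenol oxygen (self-condensation) could compete, and the active ester could hydrolyse during purification; both are assisted by the internal pyridine base. Fallback: the large fragment enters the coupling as an alkyl bromide, so it never carries an active ester. The fallback sets out from 3, which is acylated with commercial 8-bromooctanoic acid (DIC, HOAt, CH2Cl2/DMF) to give 8-bromo-N-[2-hydroxy-6-(2-methylpyridin-4-yl)phenyl]octanamide F4. F4 is used promptly and joined with 10 by the known nickel-catalysed reductive cross-electrophile coupling of N-hydroxyphthalimide esters with unactivated primary alkyl bromides (Ni(II)/bipyridine-type ligand, Zn dust, DMA, rt). This forms the same C8–C9 bond and comes back to the route at 11.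

Step 1. The free aminophenol could sequester the catalyst through N,O-chelation, the electron-rich aminophenol could be air-oxidised in hot aqueous base, and the boronate could undergo protodeboronation. Fallback: the nitrogen is carried at the nitro oxidation level through the coupling. The fallback sets out from 2, which is coupled under the same Suzuki–Miyaura conditions with commercial 3-bromo-2-nitrophenol, an activated and non-chelating bromide, to give 3-(2-methylpyridin-4-yl)-2-nitrophenol F5. Hydrogenation (H2, Pd/C, MeOH, rt) comes back to the route at 3.

**Further compounds**
F1 | step 7 | methyl 13-bromotridecanoate | COC(=O)CCCCCCCCCCCCBr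
F2 | step 7 | 13-bromotridecanoic acid | OC(=O)CCCCCCCCCCCCBr
F3 | step 7 | 13-(acetylthio)tridecanoic acid | CC(=O)SCCCCCCCCCCCCC(=O)O
F4 | step 4 | 8-bromo-N-[2-hydroxy-6-(2-methylpyridin-4-yl)phenyl]octanamide | BrCCCCCCCC(=O)Nc1c(O)cccc1-c1ccnc(C)c1
F5 | step 1 | 3-(2-methylpyridin-4-yl)-2-nitrophenol | Cc1cc(ccn1)-c1cccc(O)c1[N+](=O)[O-]
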